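The route rests on cutting the bond between oxane C5 and the first CH2 of the C16 side chain. C5 sits between the ring OCH2 carbon (C6) and, three bonds out, the side-chain carbinol carbon: a 1,5-dioxygen pattern. With C6 as an aldehyde and the carbinol as a ketone, this bond becomes an enamine Michael addition of an acyclic C7 aldehyde (carrying an enoate with an allylic acetate) to a cross-conjugated C16 vinyl ketone. One operation joins the fragments and sets C5 by catalyst control. C5 then relays its configuration to C2 when the oxane O1–C2 bond is closed by palladium allylic etherification (2,5-trans), and CBS reduction sets the carbinol.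

Key step: step 4

Assumption: hex-5-enal and methyl 2-[(acetyloxy)methyl]prop-2-enoate are taken as catalogue compounds, and geranylacetone is used as the pure E isomer.

Step 1
Reactants: 1 (E)-geranylacetone, (5E)-6,10-dimethylundeca-5,9-dien-2-one
Product: 3 (5E)-6,10-dimethylundeca-1,5,9-trien-2-yl trifluoromethanesulfonate, via kinetic lithium enolate 2 (not isolated)
Conditions: LiN(iPr)2 (1.1 equiv), THF, −78 °C; then PhNTf2, −78 → 0 °C; aqueous work-up
Reagents that add atoms: N-phenylbis(trifluoromethanesulfonimide) (PhNTf2), O=S(=O)(N(c1ccccc1)S(=O)(=O)C(F)(F)F)C(F)(F)F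
Why: Kinetic deprotonation of the methyl ketone on the methyl side and O-triflation of the less substituted enolate (enol triflate formation) should give the 2-triflyloxy-1-alkene without touching the trisubstituted alkenes.

Step 2
Reactants: 3 (5E)-6,10-dimethylundeca-1,5,9-trien-2-yl trifluoromethanesulfonate
Product: 4 (7E)-8,12-dimethyl-4-methylidenetrideca-1,7,11-trien-3-one
Conditions: Pd(PPh3)4 (3 mol%), LiCl (3 equiv), CO (3 atm), tributyl(vinyl)stannane (1.1 equiv), BHT (trace), THF, 55 °C; product kept cold and used promptly
Reagents that add atoms: carbon monoxide, [C-]#[O+]; tributyl(vinyl)stannane, C=C[Sn](CCCC)(CCCC)CCCC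
Why: Carbonylative Stille coupling (oxidative addition of the enol triflate to zerovalent palladium, CO insertion, vinyl transfer from tin, reductive elimination) should give the divinyl ketone, with CO pressure and LiCl suppressing direct vinyl–vinyl coupling.

Step 3
Reactants: 5 hex-5-enal; 6 methyl 2-[(acetyloxy)methyl]prop-2-enoate (3 equiv)
Product: 7 methyl (2E)-2-[(acetyloxy)methyl]-7-oxohept-2-enoate
Conditions: second-generation Hoveyda–Grubbs catalyst RuCl2(H2IMes)(=CH-C6H4-2-OiPr) (5 mol%), CH2Cl2, 40 °C
Reagents that add atoms: none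
Why: Olefin cross-metathesis of a terminal alkene with an excess of a 2-substituted acrylate should give the trisubstituted enoate with the chain trans to the ester, the aldehyde being tolerated by the ruthenium carbene; either alkene geometry would serve, because step 6 passes through a π-allyl complex.

Step 4
Reactants: 7 methyl (2E)-2-[(acetyloxy)methyl]-7-oxohept-2-enoate; 4 (7E)-8,12-dimethyl-4-methylidenetrideca-1,7,11-trien-3-one (1.3 equiv)
Product: 8 methyl (2E,6R,13E)-2-[(acetyloxy)methyl]-6-formyl-14,18-dimethyl-10-methylidene-9-oxononadeca-2,13,17-trienoate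
Conditions: (S)-2-[methoxy(diphenyl)methyl]pyrrolidine (10 mol%), ethyl 3,4-dihydroxybenzoate (20 mol%), neat (or 2 M in CHCl3), 4 °C; rapid filtration through silica
Reagents that add atoms: none
Why: The (S)-amine condenses with aldehyde 7 to the E-anti enamine, whose α-carbon (the CH2 next to the formyl group, the future ring C5) adds to the unsubstituted vinyl terminus of dienone 4, and hydrolysis of the resulting iminium ion releases 8 and the amine; the three-carbon tether between the new centre and the enoate CH= stays as two CH2 groups, so C6 of 8 carries the formyl group. The closest known reaction type is the diarylprolinol-ether-catalysed enamine Michael addition of unbranched aldehydes to vinyl ketones with a catechol hydrogen-bond cocatalyst. No ring is closed in this step; the oxane is closed in step 6. The one new stereocentre (C5 of the target) is under catalyst control: the methoxydiphenylmethyl group shields the Re face of the enamine, so the enone is attacked from the Si face, which gives (6R) in 8 and corresponds to (5S) in the target (same spatial arrangement, changed CIP ranking). The step needs site selectivity between the two enone termini of 4 and against the enoate of 7, which is secured because the 1,1-disubstituted terminus and the trisubstituted enoate are far less electrophilic than an unsubstituted vinyl ketone; epimerisation of 8 should be slow because the α-branched aldehyde re-forms an enamine with the bulky amine only reluctantly.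

Step 5
Reactants: 8 methyl (2E,6R,13E)-2-[(acetyloxy)methyl]-6-formyl-14,18-dimethyl-10-methylidene-9-oxononadeca-2,13,17-trienoate
Product: 10 methyl (2E,6R,9R,13E)-2-[(acetyloxy)methyl]-9-hydroxy-6-(hydroxymethyl)-14,18-dimethyl-10-methylidenenonadeca-2,13,17-trienoate, via bis(catecholboryl) ether 9 (not isolated)
Conditions: (S)-Me-CBS oxazaborolidine [(3aS)-1-methyl-3,3-diphenyltetrahydro-1H,3H-pyrrolo[1,2-c][1,3,2]oxazaborole] (0.5 equiv), catecholborane (3 equiv), CH2Cl2/toluene, −78 °C; MeOH, then aqueous NaHCO3
Reagents that add atoms: none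
Why: CBS reduction takes the aldehyde to the primary alcohol and reduces the enone 1,2 with hydride delivered to the face fixed by the (S)-oxazaborolidine (1-substituted vinyl group as the large, CH2CH2 chain as the small substituent), which should give the (R)-carbinol, while catecholborane at −78 °C leaves alkenes, enoate and acetate alone.

Step 6
Reactants: 10 methyl (2E,6R,9R,13E)-2-[(acetyloxy)methyl]-9-hydroxy-6-(hydroxymethyl)-14,18-dimethyl-10-methylidenenonadeca-2,13,17-trienoate
Product: 11 methyl 2-[(2R,5S)-5-[(3R,7E)-3-hydroxy-8,12-dimethyl-4-methylidenetrideca-7,11-dien-1-yl]oxan-2-yl]prop-2-enoate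
Conditions: Pd(PPh3)4 (5 mol%), Et3N (2 equiv), THF, 40 °C
Reagents that add atoms: none
Why: Tsuji–Trost allylic etherification: zerovalent palladium ionises the allylic acetate to a 2-(methoxycarbonyl)-π-allyl complex, and the primary hydroxyl attacks its substituted terminus in a 6-exo chair-like transition state (ring atoms O, CH2, CH, CH2, CH2, CH) with the C5 chain and the allyl unit both equatorial, so C2 should be set trans to C5 by substrate control; the secondary carbinol cannot reach the allyl unit through a normal-sized ring.

Step 7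
Reactants: 11 methyl 2-[(2R,5S)-5-[(3R,7E)-3-hydroxy-8,12-dimethyl-4-methylidenetrideca-7,11-dien-1-yl]oxan-2-yl]prop-2-enoate
Product: 13 2-[(2R,5S)-5-[(3R,7E)-3-hydroxy-8,12-dimethyl-4-methylidenetrideca-7,11-dien-1-yl]oxan-2-yl]prop-2-enoic acid (CNP0197923.2), via lithium carboxylate 12 (not isolated)
Conditions: LiOH·H2O (3 equiv), THF/H2O (3:1), 0 °C → rt; then 1 M HCl to pH 3–4 at 0 °C
Reagents that add atoms: lithium hydroxide, [Li+].[OH-]
Why: Saponification of the methyl ester (acyl–oxygen cleavage) and mild acidification should give the acid, since the oxane, the allylic alcohol and the alkenes are inert to aqueous LiOH and no stereocentre is epimerisable under these conditions.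

Compound list
1 | (E)-geranylacetone, (5E)-6,10-dimethylundeca-5,9-dien-2-one | CC(=O)CC/C=C(\C)CCC=C(C)C | starting material
2 | lithium (5E)-6,10-dimethylundeca-1,5,9-trien-2-olate (kinetic enolate) | C=C([O-])CC/C=C(\C)CCC=C(C)C.[Li+] | intermediate
3 | (5E)-6,10-dimethylundeca-1,5,9-trien-2-yl trifluoromethanesulfonate | C=C(OS(=O)(=O)C(F)(F)F)CC/C=C(\C)CCC=C(C)C | intermediate
4 | (7E)-8,12-dimethyl-4-methylidenetrideca-1,7,11-trien-3-one | C=CC(=O)C(=C)CC/C=C(\C)CCC=C(C)C | intermediate
5 | hex-5-enal | C=CCCCC=O | starting material
6 | methyl 2-[(acetyloxy)methyl]prop-2-enoate | C=C(COC(C)=O)C(=O)OC | starting material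
7 | methyl (2E)-2-[(acetyloxy)methyl]-7-oxohept-2-enoate | O=CCCC/C=C(\COC(C)=O)C(=O)OC | intermediate
8 | methyl (2E,6R,13E)-2-[(acetyloxy)methyl]-6-formyl-14,18-dimethyl-10-methylidene-9-oxononadeca-2,13,17-trienoate | O=C[C@@H](CCC(=O)C(=C)CC/C=C(\C)CCC=C(C)C)CC/C=C(\COC(C)=O)C(=O)OC | intermediate
9 | methyl (2E,6R,9R,13E)-2-[(acetyloxy)methyl]-9-[(1,3,2-benzodioxaborol-2-yl)oxy]-6-{[(1,3,2-benzodioxaborol-2-yl)oxy]methyl}-14,18-dimethyl-10-methylidenenonadeca-2,13,17-trienoate | B1(OC[C@@H](CC[C@@H](OB2Oc3ccccc3O2)C(=C)CC/C=C(\C)CCC=C(C)C)CC/C=C(\COC(C)=O)C(=O)OC)Oc2ccccc2O1 | intermediate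
10 | methyl (2E,6R,9R,13E)-2-[(acetyloxy)methyl]-9-hydroxy-6-(hydroxymethyl)-14,18-dimethyl-10-methylidenenonadeca-2,13,17-trienoate | OC[C@@H](CC[C@@H](O)C(=C)CC/C=C(\C)CCC=C(C)C)CC/C=C(\COC(C)=O)C(=O)OC | intermediate
11 | methyl 2-[(2R,5S)-5-[(3R,7E)-3-hydroxy-8,12-dimethyl-4-methylidenetrideca-7,11-dien-1-yl]oxan-2-yl]prop-2-enoate | C=C(CC/C=C(\C)CCC=C(C)C)[C@H](O)CC[C@H]1CC[C@H](C(=C)C(=O)OC)OC1 | intermediate
12 | lithium 2-[(2R,5S)-5-[(3R,7E)-3-hydroxy-8,12-dimethyl-4-methylidenetrideca-7,11-dien-1-yl]oxan-2-yl]prop-2-enoate | C=C(CC/C=C(\C)CCC=C(C)C)[C@H](O)CC[C@H]1CC[C@H](C(=C)C(=O)[O-])OC1.[Li+] | intermediate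
13 | 2-[(2R,5S)-5-[(3R,7E)-3-hydroxy-8,12-dimethyl-4-methylidenetrideca-7,11-dien-1-yl]oxan-2-yl]prop-2-enoic acid | C=C(CC/C=C(\C)CCC=C(C)C)[C@H](O)CC[C@H]1CC[C@H](C(=C)C(=O)O)OC1 | target

Total step count: 7
Longest linear sequence: 6 steps (steps 1, 2, 4, 5, 6, 7, from geranylacetone)

Steps most likely to fail

Step 4. The amine may be consumed by conjugate addition to the dienone or by allylic substitution on the acetoxymethyl enoate, the dienone may oligomerise, or the new centre may erode through re-enamination of the product. The fallback moves the union to an auxiliary-controlled titanium enolate at the carboxylic acid oxidation level and installs the acetoxymethyl enoate only afterwards; it sets out from 5 (with 4 and 6 as before) and comes back at 10. Aldehyde 5 is oxidised (NaClO2, NaH2PO4, 2-methylbut-2-ene, tBuOH/H2O) to hex-5-enoic acid F1. This is activated with PivCl/Et3N and joined to (S)-4-benzyloxazolidin-2-one in the presence of LiCl to give the N-acyl oxazolidinone F2. Its chelated Z-titanium enolate (TiCl3(OiPr) from TiCl4 and Ti(OiPr)4, iPr2NEt, CH2Cl2, 0 °C) should add to the unsubstituted vinyl terminus of dienone 4 anti to the benzyl group, in the same sense as the catalytic step, to give the keto imide F3. (S)-Me-CBS/catecholborane at −78 °C should then give the hydroxy imide F4. LiBH4 (THF, 1 equiv MeOH, 0 °C) removes the auxiliary reductively, and would equally reduce any δ-lactone formed from F4, to give the diol F5. Cross-metathesis of the terminal alkene of F5 with an excess of 6 under the conditions of step 3 should deliver diol 10.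

Step 3. Conversion may be low in the cross-metathesis of the hindered, electron-poor 2-substituted acrylate, with self-metathesis of the aldehyde competing. The fallback builds the same enoate by carbonyl addition instead of metathesis; it sets out from 5 and comes back at 7. A Morita–Baylis–Hillman reaction of 5 with methyl acrylate (DABCO, neat, rt) gives the racemic allylic alcohol F6. Ac2O with catalytic TMSOTf (CH2Cl2, 0 °C) acetylates it with allylic transposition to the rearranged dienoate acetate F7. Ozonolysis of the terminal alkene only (O3, CH2Cl2/MeOH, −78 °C, Sudan Red end-point, then Me2S) should return 7, the electron-poor trisubstituted enoate reacting much more slowly.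

Step 6. The ring closure may show insufficient trans selectivity, or the π-allyl complex may lose a β-hydride to give a diene. The fallback leaves the metal π-allyl manifold for Lewis-base catalysis; it sets out from 10 and comes back at 11. DABCO (1.1 equiv, THF, rt) displaces the acetate to give the allylic DABCO-ium acetate F8. On addition of Cs2CO3 the primary alkoxide should add at the enoate β-carbon with loss of DABCO (SN2′, 6-exo). Because the amine can re-add to the product acrylate and re-open the ring, this closure should be able to drain towards the diequatorial 2,5-trans isomer 11.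

Further compounds
F1 | step 4 | hex-5-enoic acid | C=CCCCC(=O)O
F2 | step 4 | (4S)-4-benzyl-3-(hex-5-enoyl)-1,3-oxazolidin-2-one | C=CCCCC(=O)N1[C@@H](Cc2ccccc2)COC1=O
F3 | step 4 | (4S)-4-benzyl-3-[(2R,9E)-2-(but-3-en-1-yl)-10,14-dimethyl-6-methylidene-5-oxopentadeca-9,13-dienoyl]-1,3-oxazolidin-2-one | O=C([C@@H](CCC(=O)C(=C)CC/C=C(\C)CCC=C(C)C)CCC=C)N1[C@@H](Cc2ccccc2)COC1=O
F4 | step 4 | (4S)-4-benzyl-3-[(2R,5R,9E)-2-(but-3-en-1-yl)-5-hydroxy-10,14-dimethyl-6-methylidenepentadeca-9,13-dienoyl]-1,3-oxazolidin-2-one | O=C([C@@H](CC[C@@H](O)C(=C)CC/C=C(\C)CCC=C(C)C)CCC=C)N1[C@@H](Cc2ccccc2)COC1=O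
F5 | step 4 | (2R,5R,9E)-2-(but-3-en-1-yl)-10,14-dimethyl-6-methylidenepentadeca-9,13-diene-1,5-diol | OC[C@@H](CC[C@@H](O)C(=C)CC/C=C(\C)CCC=C(C)C)CCC=C
F6 | step 3 | methyl 3-hydroxy-2-methylideneoct-7-enoate (racemic) | C=CCCCC(O)C(=C)C(=O)OC
F7 | step 3 | methyl (2E)-2-[(acetyloxy)methyl]octa-2,7-dienoate | C=CCCC/C=C(\COC(C)=O)C(=O)OC
F8 | step 6 | methyl (2E,6R,9R,13E)-2-[(1,4-diazabicyclo[2.2.2]octan-1-ium-1-yl)methyl]-9-hydroxy-6-(hydroxymethyl)-14,18-dimethyl-10-methylidenenonadeca-2,13,17-trienoate acetate | OC[C@@H](CC[C@@H](O)C(=C)CC/C=C(\C)CCC=C(C)C)CC/C=C(\C[N+]12CCN(CC1)CC2)C(=O)OC.CC(=O)[O-]
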